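**Plan**

Locants are those of bicyclo[3.2.1]oct-3-ene-2,8-dione: C1 = CH between the two C=O, C5 = other bridgehead, C6 = CH(3,5-dioxygenated aryl), C7 = CH(3,4-dioxygenated aryl).
- Retrosynthesis: after O-demethylation, the two acyl–carbon bonds C1–C2 and C5–C8 are cut together, opening both rings to an acyclic 8-methyl 1-phenyl oct-6-enedioate. This chain is cut at its CH2–C(sp2) bond (alkyl iodide + styryl enol triflate), then between the two aryl-bearing carbons (arylacetic ester + cinnamyl carbonate).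
- Enabling feature: ring C1–C2–C3–C4–C5–C8 is a 1,3-diketone. C8(=O) is bonded to C5, the γ-carbon of the C2(=O)–C3=C4 enone, and C2(=O) is bonded to C1, the α-carbon of the C8 ketone. Both bonds are therefore enolate acylations, and the first creates the nucleophile for the second.
- Forward: Ir/isothiourea allylation joins C6–C7; iodide; Negishi coupling adds the styryl dienoate; the vinyl group becomes CH2CO2Ph; one cascade closes the cyclopentanone (C5–C8), then the cyclohexenone (C1–C2); BBr3 unmasks the phenols.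
- Stereochemistry: C6 and C7 come from the catalyst pair in step 3. C5 is set by 1,2-induction from C6 in the first ring closure (arm trans to the aryl group). C1 is dictated by the bridge.

Key step: step 11

Assumption: the six phenols are carried as methyl ethers to the last step, and 3,4-dimethoxycinnamyl alcohol 3 is taken as a purchasable starting material.

**Step 1**
Reactants: 1 (3,5-dimethoxyphenyl)acetic acid
Product: 2 pentafluorophenyl (3,5-dimethoxyphenyl)acetate
Conditions: C6F5OH, DCC, CH2Cl2, 0 °C → rt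
Reagents that add atoms: pentafluorophenol, Oc1c(F)c(F)c(F)c(F)c1F
Why: Carbodiimide (Steglich-type) esterification gives the activated aryl ester that serves as the acyl donor for isothiourea (C1-ammonium enolate) catalysis.

**Step 2**
Reactants: 3 (E)-3-(3,4-dimethoxyphenyl)prop-2-en-1-ol
Product: 4 tert-butyl (E)-3-(3,4-dimethoxyphenyl)prop-2-en-1-yl carbonate
Conditions: Boc2O, DMAP (10 mol %), CH2Cl2, 0 °C → rt
Reagents that add atoms: di-tert-butyl dicarbonate, CC(C)(C)OC(=O)OC(=O)OC(C)(C)C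
Why: DMAP-catalysed O-tert-butoxycarbonylation of the primary allylic alcohol gives the ionisable linear carbonate needed for Ir-allyl chemistry.

**Step 3**
Reactants: 2 pentafluorophenyl (3,5-dimethoxyphenyl)acetate; 4 tert-butyl (E)-3-(3,4-dimethoxyphenyl)prop-2-en-1-yl carbonate
Product: 6 (2S,3S)-3-(3,4-dimethoxyphenyl)-2-(3,5-dimethoxyphenyl)pent-4-en-1-ol, via pentafluorophenyl ester 5 (not isolated)
Conditions: [Ir(cod)Cl]2 (2 mol %), Feringa-type phosphoramidite (4 mol %, cyclometallated), benzotetramisole (10 mol %), THF, rt, each catalyst as the enantiomer matched to 2S,3S; then LiAlH4, THF, 0 °C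
Reagents that add atoms: none
Why: Branched-selective Ir-catalysed asymmetric allylic alkylation run jointly with isothiourea (C1-ammonium enolate) catalysis should set the allylic centre through the Ir–phosphoramidite and the α-centre through benzotetramisole (stereodivergent pairing, here the threo 2S,3S pair), and the epimerisable α-aryl ester 5 is reduced at once to the alcohol.

**Step 4**
Reactants: 6 (2S,3S)-3-(3,4-dimethoxyphenyl)-2-(3,5-dimethoxyphenyl)pent-4-en-1-ol
Product: 7 (3S,4S)-5-iodo-3-(3,4-dimethoxyphenyl)-4-(3,5-dimethoxyphenyl)pent-1-ene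
Conditions: I2, PPh3, imidazole, CH2Cl2, 0 °C → rt
Reagents that add atoms: iodine, II
Why: Appel iodination proceeds by SN2 displacement at the primary carbon and leaves both stereocentres untouched.

**Step 5**
Reactants: 8 (E)-3-(3,4-dimethoxyphenyl)prop-2-enoic acid; 9 potassium methyl malonate
Product: 11 methyl (E)-5-(3,4-dimethoxyphenyl)-3-oxopent-4-enoate, via acyl imidazole 10 (not isolated)
Conditions: CDI, THF, rt; then 9, MgCl2, THF, rt → 50 °C; 1 M HCl work-up
Reagents that add atoms: none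
Why: Masamune–Brooks decarboxylative Claisen condensation: the acyl imidazole acylates the magnesium malonate half-ester and loss of CO2 gives the β-keto ester without touching the cinnamoyl double bond.

**Step 6**
Reactants: 11 methyl (E)-5-(3,4-dimethoxyphenyl)-3-oxopent-4-enoate
Product: 12 methyl (2Z,4E)-5-(3,4-dimethoxyphenyl)-3-(trifluoromethylsulfonyloxy)penta-2,4-dienoate
Conditions: Tf2O, sat. aq. LiOH, toluene, 5 °C
Reagents that add atoms: trifluoromethanesulfonic anhydride, O=S(=O)(OS(=O)(=O)C(F)(F)F)C(F)(F)F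
Why: O-Triflation of the lithium-chelated (Z)-enolate of a β-keto ester (stereoselective enol triflate formation) places OTf cis to the ester, so the alkyl group introduced next ends up cis to the ester.

**Step 7**
Reactants: 7 (3S,4S)-5-iodo-3-(3,4-dimethoxyphenyl)-4-(3,5-dimethoxyphenyl)pent-1-ene; 12 methyl (2Z,4E)-5-(3,4-dimethoxyphenyl)-3-(trifluoromethylsulfonyloxy)penta-2,4-dienoate
Product: 14 methyl (2E,4E)-5-(3,4-dimethoxyphenyl)-3-[(2S,3S)-3-(3,4-dimethoxyphenyl)-2-(3,5-dimethoxyphenyl)pent-4-en-1-yl]penta-2,4-dienoate, via alkylzinc iodide 13 (not isolated)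
Conditions: Zn dust (activated), LiCl, THF, 40 °C; then 12, PdCl2(dppf) (5 mol %), THF, rt → 50 °C
Reagents that add atoms: none
Why: Zinc insertion into the primary iodide followed by Negishi sp3–sp2 coupling with the electron-poor enol triflate should proceed with retention of alkene geometry and without touching the stereocentres.

**Step 8**
Reactants: 14 methyl (2E,4E)-5-(3,4-dimethoxyphenyl)-3-[(2S,3S)-3-(3,4-dimethoxyphenyl)-2-(3,5-dimethoxyphenyl)pent-4-en-1-yl]penta-2,4-dienoate
Product: 16 methyl (2E,4E)-5-(3,4-dimethoxyphenyl)-3-[(2S,3S)-3-(3,4-dimethoxyphenyl)-2-(3,5-dimethoxyphenyl)-5-hydroxypentyl]penta-2,4-dienoate, via B-alkyl-9-BBN adduct 15 (not isolated)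
Conditions: 9-BBN, THF, 0 °C → rt; then 30% H2O2, aq. NaOAc, 0 °C → rt
Reagents that add atoms: hydrogen peroxide, OO
Why: Anti-Markovnikov hydroboration with 9-BBN is selective for the monosubstituted terminal alkene over the conjugated dienoate and the styryl bond, and buffered peroxide oxidation spares the methyl ester.

**Step 9**
Reactants: 16 methyl (2E,4E)-5-(3,4-dimethoxyphenyl)-3-[(2S,3S)-3-(3,4-dimethoxyphenyl)-2-(3,5-dimethoxyphenyl)-5-hydroxypentyl]penta-2,4-dienoate
Product: 18 (3S,4S,6E)-3-(3,4-dimethoxyphenyl)-4-(3,5-dimethoxyphenyl)-6-[(E)-2-(3,4-dimethoxyphenyl)ethenyl]-8-methoxy-8-oxooct-6-enoic acid, via aldehyde 17 (not isolated)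
Conditions: TEMPO (20 mol %), PhI(OAc)2 (2.5 equiv), MeCN/H2O 1:1, rt
Reagents that add atoms: water, O
Why: Oxoammonium (TEMPO/PhI(OAc)2) oxidation in aqueous acetonitrile takes the primary alcohol through the aldehyde hydrate to the acid under near-neutral conditions that leave alkenes and electron-rich arenes alone.

**Step 10**
Reactants: 18 (3S,4S,6E)-3-(3,4-dimethoxyphenyl)-4-(3,5-dimethoxyphenyl)-6-[(E)-2-(3,4-dimethoxyphenyl)ethenyl]-8-methoxy-8-oxooct-6-enoic acid
Product: 19 8-methyl 1-phenyl (3S,4S,6E)-3-(3,4-dimethoxyphenyl)-4-(3,5-dimethoxyphenyl)-6-[(E)-2-(3,4-dimethoxyphenyl)ethenyl]oct-6-enedioate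
Conditions: PhOH, DCC, DMAP (cat.), CH2Cl2, 0 °C → rt
Reagents that add atoms: phenol, Oc1ccccc1
Why: Steglich esterification installs the phenyl ester, which serves in step 11 as a latent ketene because phenoxide is a good E1cB leaving group.

**Step 11**
Reactants: 19 8-methyl 1-phenyl (3S,4S,6E)-3-(3,4-dimethoxyphenyl)-4-(3,5-dimethoxyphenyl)-6-[(E)-2-(3,4-dimethoxyphenyl)ethenyl]oct-6-enedioate
Product: 23 (1S,5R,6R,7R)-7-(3,4-dimethoxyphenyl)-6-(3,5-dimethoxyphenyl)-4-[(E)-2-(3,4-dimethoxyphenyl)ethenyl]bicyclo[3.2.1]oct-3-ene-2,8-dione, via dilithium bis-enolate 20 (not isolated), via ketene lithium dienolate 21 (not isolated), via lithium cyclopentenolate 22 (not isolated)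
Conditions: LiHMDS (2.1 equiv), THF (0.02 M), −78 °C, 19 added to the base, 1 h; then −78 → 0 °C; AcOH quench
Reagents that add atoms: none
Why: Proposed new method: two equivalents of LiHMDS should convert 19 at −78 °C into bis-enolate 20 (α-deprotonation of the phenyl ester, γ-deprotonation of the dienoate at the CH2 syn to the ester carbonyl); on warming only the phenyl ester enolate loses phenoxide (E1cB) to give ketene 21, whose sp carbon is attacked in the ketene plane by the γ-carbon of the dienolate, and the enolate 22 so formed, enolised specifically toward the unsubstituted α-carbon because that carbon was the ketene terminus, adds to the regenerated methyl ester and expels methoxide to give 23, which has no enolisable position. The closest known reaction types are the Dieckmann/Claisen condensation, its vinylogous (γ-acylation) variant and the ketene pathway of aryl ester enolate condensations; new is the merger of both acylations into one cascade to a bridged non-enolisable β-diketone, with the ketene dictating which α-carbon of the nascent cyclopentanone carries the enolate. The cyclopentanone closes by a 5-(enolexo)-exo-dig attack on the ketene C=O and the cyclohexenone by a 6-(enolendo)-exo-trig addition to the ester. C5 is set in the first closure with the dienoate arm trans to the neighbouring 3,5-dimethoxyphenyl group on C6 (1,2-induction, all-trans cyclopentanone), and C1 is then fixed by the bridge because the three-atom arm can reach the enolate carbon only from its own face. The step needs γ- over α-attack of the dienolate (five- versus seven-membered ring), the ester kept cis to the new ring across C3=C4 (Li-bridged closed transition state in which the dienolate oxygen delivers the ketene to the syn γ-carbon), C- over O-acylation and 1,2- over 1,6-addition in the last bond formation (six-membered Li chelate, methyl ester electrophile, electron-rich δ-aryl), and no proton transfer from the acidic C5–H to the C1 enolate (exactly two equivalents of base, low temperature, fast intramolecular closure).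

**Step 12**
Reactants: 23 (1S,5R,6R,7R)-7-(3,4-dimethoxyphenyl)-6-(3,5-dimethoxyphenyl)-4-[(E)-2-(3,4-dimethoxyphenyl)ethenyl]bicyclo[3.2.1]oct-3-ene-2,8-dione
Product: 24 jezonodione, (1S,5R,6R,7R)-7-(3,4-dihydroxyphenyl)-6-(3,5-dihydroxyphenyl)-4-[(E)-2-(3,4-dihydroxyphenyl)ethenyl]bicyclo[3.2.1]oct-3-ene-2,8-dione
Conditions: BBr3 (12 equiv), CH2Cl2, −78 °C → rt; ice-water quench
Reagents that add atoms: none
Why: Lewis acid-mediated cleavage of aryl methyl ethers (BBr3) is the standard final unmasking of stilbenoid polyphenols, and since both bridgeheads are non-enolisable no stereocentre can epimerise.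

**Compound list**

1 | (3,5-dimethoxyphenyl)acetic acid | OC(=O)Cc1cc(OC)cc(OC)c1 | starting material
2 | pentafluorophenyl (3,5-dimethoxyphenyl)acetate | O=C(Cc1cc(OC)cc(OC)c1)Oc1c(F)c(F)c(F)c(F)c1F | intermediate
3 | (E)-3-(3,4-dimethoxyphenyl)prop-2-en-1-ol | OC/C=C/c1ccc(OC)c(OC)c1 | starting material
4 | tert-butyl (E)-3-(3,4-dimethoxyphenyl)prop-2-en-1-yl carbonate | CC(C)(C)OC(=O)OC/C=C/c1ccc(OC)c(OC)c1 | intermediate
5 | pentafluorophenyl (2S,3S)-3-(3,4-dimethoxyphenyl)-2-(3,5-dimethoxyphenyl)pent-4-enoate | O=C(Oc1c(F)c(F)c(F)c(F)c1F)[C@@H]([C@H](C=C)c1ccc(OC)c(OC)c1)c1cc(OC)cc(OC)c1 | intermediate (not isolated)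
6 | (2S,3S)-3-(3,4-dimethoxyphenyl)-2-(3,5-dimethoxyphenyl)pent-4-en-1-ol | OC[C@@H]([C@H](C=C)c1ccc(OC)c(OC)c1)c1cc(OC)cc(OC)c1 | intermediate
7 | (3S,4S)-5-iodo-3-(3,4-dimethoxyphenyl)-4-(3,5-dimethoxyphenyl)pent-1-ene | IC[C@@H]([C@H](C=C)c1ccc(OC)c(OC)c1)c1cc(OC)cc(OC)c1 | intermediate
8 | (E)-3-(3,4-dimethoxyphenyl)prop-2-enoic acid (3,4-dimethoxycinnamic acid) | OC(=O)/C=C/c1ccc(OC)c(OC)c1 | starting material
9 | potassium methyl malonate (potassium 3-methoxy-3-oxopropanoate) | COC(=O)CC(=O)[O-].[K+] | starting material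
10 | (E)-3-(3,4-dimethoxyphenyl)-1-(imidazol-1-yl)prop-2-en-1-one | O=C(/C=C/c1ccc(OC)c(OC)c1)n1ccnc1 | intermediate (not isolated)
11 | methyl (E)-5-(3,4-dimethoxyphenyl)-3-oxopent-4-enoate | COC(=O)CC(=O)/C=C/c1ccc(OC)c(OC)c1 | intermediate
12 | methyl (2Z,4E)-5-(3,4-dimethoxyphenyl)-3-(trifluoromethylsulfonyloxy)penta-2,4-dienoate (OTf cis to CO2Me) | COC(=O)/C=C(/C=C/c1ccc(OC)c(OC)c1)OS(=O)(=O)C(F)(F)F | intermediate
13 | [(2S,3S)-3-(3,4-dimethoxyphenyl)-2-(3,5-dimethoxyphenyl)pent-4-en-1-yl]zinc iodide | I[Zn]C[C@@H]([C@H](C=C)c1ccc(OC)c(OC)c1)c1cc(OC)cc(OC)c1 | intermediate (not isolated)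
14 | methyl (2E,4E)-5-(3,4-dimethoxyphenyl)-3-[(2S,3S)-3-(3,4-dimethoxyphenyl)-2-(3,5-dimethoxyphenyl)pent-4-en-1-yl]penta-2,4-dienoate (alkyl chain cis to CO2Me) | COC(=O)/C=C(/C=C/c1ccc(OC)c(OC)c1)C[C@@H]([C@H](C=C)c1ccc(OC)c(OC)c1)c1cc(OC)cc(OC)c1 | intermediate
15 | B-alkyl-9-BBN adduct of 14 (boron on the terminal carbon of the former vinyl group) | COC(=O)/C=C(/C=C/c1ccc(OC)c(OC)c1)C[C@@H]([C@H](CCB1C2CCCC1CCC2)c1ccc(OC)c(OC)c1)c1cc(OC)cc(OC)c1 | intermediate (not isolated)
16 | methyl (2E,4E)-5-(3,4-dimethoxyphenyl)-3-[(2S,3S)-3-(3,4-dimethoxyphenyl)-2-(3,5-dimethoxyphenyl)-5-hydroxypentyl]penta-2,4-dienoate | COC(=O)/C=C(/C=C/c1ccc(OC)c(OC)c1)C[C@@H]([C@H](CCO)c1ccc(OC)c(OC)c1)c1cc(OC)cc(OC)c1 | intermediate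
17 | methyl (2E,4E)-5-(3,4-dimethoxyphenyl)-3-[(2S,3S)-3-(3,4-dimethoxyphenyl)-2-(3,5-dimethoxyphenyl)-5-oxopentyl]penta-2,4-dienoate | COC(=O)/C=C(/C=C/c1ccc(OC)c(OC)c1)C[C@@H]([C@H](CC=O)c1ccc(OC)c(OC)c1)c1cc(OC)cc(OC)c1 | intermediate (not isolated)
18 | (3S,4S,6E)-3-(3,4-dimethoxyphenyl)-4-(3,5-dimethoxyphenyl)-6-[(E)-2-(3,4-dimethoxyphenyl)ethenyl]-8-methoxy-8-oxooct-6-enoic acid | COC(=O)/C=C(/C=C/c1ccc(OC)c(OC)c1)C[C@@H]([C@H](CC(=O)O)c1ccc(OC)c(OC)c1)c1cc(OC)cc(OC)c1 | intermediate
19 | 8-methyl 1-phenyl (3S,4S,6E)-3-(3,4-dimethoxyphenyl)-4-(3,5-dimethoxyphenyl)-6-[(E)-2-(3,4-dimethoxyphenyl)ethenyl]oct-6-enedioate | COC(=O)/C=C(/C=C/c1ccc(OC)c(OC)c1)C[C@@H]([C@H](CC(=O)Oc1ccccc1)c1ccc(OC)c(OC)c1)c1cc(OC)cc(OC)c1 | intermediate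
20 | dilithium bis-enolate of 19 (phenyl ester enolate plus methyl ester dienolate; enolate geometries not defined) | [Li]OC(OC)=CC(/C=C/c1ccc(OC)c(OC)c1)=C[C@@H]([C@H](C=C(O[Li])Oc1ccccc1)c1ccc(OC)c(OC)c1)c1cc(OC)cc(OC)c1 | intermediate (not isolated)
21 | ketene formed from 20 by loss of lithium phenoxide, still carrying the lithium dienolate | [Li]OC(OC)=CC(/C=C/c1ccc(OC)c(OC)c1)=C[C@@H]([C@H](C=C=O)c1ccc(OC)c(OC)c1)c1cc(OC)cc(OC)c1 | intermediate (not isolated)
22 | lithium enolate of the all-trans 2,3,4-trisubstituted cyclopentanone (enolate toward the CH next to the 3,4-dimethoxyphenyl carbon; dienoate arm trans to the 3,5-dimethoxyphenyl group, ester cis to the ring) | COC(=O)/C=C(/C=C/c1ccc(OC)c(OC)c1)[C@@H]1C(O[Li])=C[C@H](c2ccc(OC)c(OC)c2)[C@H]1c1cc(OC)cc(OC)c1 | intermediate (not isolated)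
23 | (1S,5R,6R,7R)-7-(3,4-dimethoxyphenyl)-6-(3,5-dimethoxyphenyl)-4-[(E)-2-(3,4-dimethoxyphenyl)ethenyl]bicyclo[3.2.1]oct-3-ene-2,8-dione (C6 aryl exo, C7 aryl endo) | O=C1C=C(/C=C/c2ccc(OC)c(OC)c2)[C@@H]2C(=O)[C@H]1[C@H](c1ccc(OC)c(OC)c1)[C@H]2c1cc(OC)cc(OC)c1 | intermediate
24 | jezonodione | O=C1C=C(/C=C/c2ccc(O)c(O)c2)[C@@H]2C(=O)[C@H]1[C@H](c1ccc(O)c(O)c1)[C@H]2c1cc(O)cc(O)c1 | target

**Step count**

Total: 12 steps. Longest linear sequence: 9 steps (1 → 2 → 6 → 7 → 14 → 16 → 18 → 19 → 23 → 24; steps 1, 3, 4, 7, 8, 9, 10, 11, 12).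

**Steps most likely to fail**

Step 11 (Proposed new method). The cascade may stall after the first ring closure. Possible causes are intermolecular proton transfer from the doubly activated C5–H to the ring enolate, γ-acylation through the dienolate conformer that leaves the ester trans to the new ring, or incomplete γ-deprotonation that lets the ketene be consumed by other pathways. The fallback uses known reactions only and sets out from 19. Potassium tert-butoxide (1.1 equiv, THF, 0 °C) should effect only the vinylogous Dieckmann closure and, after acidification, give the all-trans cyclopentanone keto ester F1. DIBAL-H (CH2Cl2, −78 °C) should reduce ketone and ester to the diol F2. Dess–Martin periodinane should oxidise both alcohols to the keto enal F3. DBU (cat., CH2Cl2, rt) should equilibrate the enal geometry through the extended enolate and close the six-membered ring by intramolecular aldol addition, as in Stork–Landesman-type bicyclo[3.2.1]octane ketol formation, to give the bridged ketol F4. Dess–Martin oxidation of the allylic alcohol comes back to the route at 23.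

Step 3. With two electron-rich partners the dual catalysis may give insufficient diastereo- or enantiocontrol or some linear allylation, and the α-aryl ester may epimerise before it is reduced. The fallback sets out from 1 and 3. DCC/DMAP esterification should give the cinnamyl arylacetate F5. Ireland–Claisen rearrangement (LiHMDS, TMSCl, THF, −78 °C → rt; (Z)-enolate, chair transition state) should give the racemic 2,3-syn acid F6. Classical resolution by crystallisation of its salt with an enantiopure 1-phenylethylamine should give the (2S,3S)-acid F7. LiAlH4 reduction comes back to the route at 6.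

Step 12. During the long exposure to BBr3 that six ethers require, Lewis-acid-induced Friedel–Crafts closure of the endo aryl ring onto the C2 carbonyl, or retro-Claisen opening of the strained dione, may compete with ether cleavage. The fallback moves the ether cleavage ahead of the ring construction and sets out from 19. BBr3 (CH2Cl2, −78 → 0 °C, water quench) on this robust open-chain diester should give the hexaphenol diester F8. TBSCl/imidazole (DMF) should give the hexakis(tert-butyldimethylsilyl) ether F9. The conditions of step 11 should give the silyl-protected bicyclic dione F10. HF·pyridine (THF/pyridine, 0 °C) comes back to the route at 24.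

**Further compounds**

F1 | step 11 | methyl (4E)-5-(3,4-dimethoxyphenyl)-3-[3-(3,4-dimethoxyphenyl)-2-(3,5-dimethoxyphenyl)-5-oxocyclopentyl]penta-2,4-dienoate, all-trans ring, 2E/2Z mixture | COC(=O)C=C(/C=C/c1ccc(OC)c(OC)c1)[C@@H]1C(=O)C[C@H](c2ccc(OC)c(OC)c2)[C@H]1c1cc(OC)cc(OC)c1
F2 | step 11 | diol from reduction of ketone and ester of F1 (carbinol configuration and 2,3-alkene geometry not defined) | OCC=C(/C=C/c1ccc(OC)c(OC)c1)[C@@H]1C(O)C[C@H](c2ccc(OC)c(OC)c2)[C@H]1c1cc(OC)cc(OC)c1
F3 | step 11 | keto enal, (4E)-5-(3,4-dimethoxyphenyl)-3-[3-(3,4-dimethoxyphenyl)-2-(3,5-dimethoxyphenyl)-5-oxocyclopentyl]penta-2,4-dienal | O=CC=C(/C=C/c1ccc(OC)c(OC)c1)[C@@H]1C(=O)C[C@H](c2ccc(OC)c(OC)c2)[C@H]1c1cc(OC)cc(OC)c1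
F4 | step 11 | bridged ketol, 2-hydroxy-7-(3,4-dimethoxyphenyl)-6-(3,5-dimethoxyphenyl)-4-[(E)-2-(3,4-dimethoxyphenyl)ethenyl]bicyclo[3.2.1]oct-3-en-8-one (carbinol configuration not defined) | OC1C=C(/C=C/c2ccc(OC)c(OC)c2)[C@@H]2C(=O)[C@H]1[C@H](c1ccc(OC)c(OC)c1)[C@H]2c1cc(OC)cc(OC)c1
F5 | step 3 | (E)-3-(3,4-dimethoxyphenyl)prop-2-en-1-yl (3,5-dimethoxyphenyl)acetate | O=C(Cc1cc(OC)cc(OC)c1)OC/C=C/c1ccc(OC)c(OC)c1
F6 | step 3 | racemic (2S*,3S*)-3-(3,4-dimethoxyphenyl)-2-(3,5-dimethoxyphenyl)pent-4-enoic acid | OC(=O)[C@@H]([C@H](C=C)c1ccc(OC)c(OC)c1)c1cc(OC)cc(OC)c1.OC(=O)[C@H]([C@@H](C=C)c1ccc(OC)c(OC)c1)c1cc(OC)cc(OC)c1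
F7 | step 3 | (2S,3S)-3-(3,4-dimethoxyphenyl)-2-(3,5-dimethoxyphenyl)pent-4-enoic acid | OC(=O)[C@@H]([C@H](C=C)c1ccc(OC)c(OC)c1)c1cc(OC)cc(OC)c1
F8 | step 12 | 8-methyl 1-phenyl (3S,4S,6E)-3-(3,4-dihydroxyphenyl)-4-(3,5-dihydroxyphenyl)-6-[(E)-2-(3,4-dihydroxyphenyl)ethenyl]oct-6-enedioate | COC(=O)/C=C(/C=C/c1ccc(O)c(O)c1)C[C@@H]([C@H](CC(=O)Oc1ccccc1)c1ccc(O)c(O)c1)c1cc(O)cc(O)c1
F9 | step 12 | hexakis(tert-butyldimethylsilyl) ether of F8 | COC(=O)/C=C(/C=C/c1ccc(O[Si](C)(C)C(C)(C)C)c(O[Si](C)(C)C(C)(C)C)c1)C[C@@H]([C@H](CC(=O)Oc1ccccc1)c1ccc(O[Si](C)(C)C(C)(C)C)c(O[Si](C)(C)C(C)(C)C)c1)c1cc(O[Si](C)(C)C(C)(C)C)cc(O[Si](C)(C)C(C)(C)C)c1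
F10 | step 12 | hexakis(tert-butyldimethylsilyl) ether of jezonodione | O=C1C=C(/C=C/c2ccc(O[Si](C)(C)C(C)(C)C)c(O[Si](C)(C)C(C)(C)C)c2)[C@@H]2C(=O)[C@H]1[C@H](c1ccc(O[Si](C)(C)C(C)(C)C)c(O[Si](C)(C)C(C)(C)C)c1)[C@H]2c1cc(O[Si](C)(C)C(C)(C)C)cc(O[Si](C)(C)C(C)(C)C)c1
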